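**Strategy.** Numbering: ring A (five-membered) is C1(CH3)–C2(O-angeloyl)–C3–C4(OH, iPr)–C5; ring B (seven-membered) is C5–C6(O-aroyl)–C7–C8(CH3)=C9–C10–C1. The plan rests on excising C7 and C8 from ring B, which leaves a cis-fused diquinane ketone with C6 bonded to C9. The feature exploited is the C7–C8(CH3)=C9 segment beside oxygenated C6: it is a but-2-ynoate inserted into that C6–C9 bond. In one operation the pyrrolidine enamine (C6=C9) adds the ynoate across C9 and C6 and the aminocyclobutene opens at C6–C9, building ring B with its methyl and alkene placed. The precursor is the C2-OTBS, C4-OTMS diquinane enamine already holding C1, C2, C4 and C5.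

Key step: step 11

**Remarks on the chemistry (assumptions)**
- The target is read as cis-fused (H-5 syn to the C1 methyl), with the C2 and C4 oxygens on the face of ring A that carries ring B and the C6 oxygen syn to H-5.
- Absolute configuration comes from (S)-4-[(tert-butyldimethylsilyl)oxy]cyclopent-2-en-1-one (C2 of the target), assumed to be purchasable as the single enantiomer.
- Ring A is made first and ring B is closed onto it, because closing ring A from a chain on C5 onto C1 of a cyclopentenone would be a 5-endo-trig process.
- C4–O is carried as the trimethylsilyl ether: it is the smallest silyl group next to the crowded C6, and it leaves in the acid step that hydrolyses the enamine.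
- The ynoate is used as its allyl ester so that the C7 carboxyl can be removed at room temperature without moving the C8=C9 alkene.

**Route**

Step 1
Reactants: 1 (S)-4-[(tert-butyldimethylsilyl)oxy]cyclopent-2-en-1-one; 2 [2-(1,3-dioxolan-2-yl)ethyl]magnesium bromide
Product: 3 (3S,4S)-4-[(tert-butyldimethylsilyl)oxy]-3-[2-(1,3-dioxolan-2-yl)ethyl]-1-[(trimethylsilyl)oxy]cyclopent-1-ene (chain trans to OTBS; used crude)
Conditions: CuBr·SMe2 (10 mol %), TMSCl, THF, −78 °C; Et3N quench
Reagents that add atoms: chlorotrimethylsilane, C[Si](C)(C)Cl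
Why: Copper-catalysed, TMSCl-accelerated conjugate addition of the Grignard reagent should place the chain on C1 anti to the C2 silyloxy group and trap the enolate as its silyl enol ether (the C1 centre set here is erased in step 2).

Step 2
Reactants: 3 silyl enol ether
Product: 4 (S)-4-[(tert-butyldimethylsilyl)oxy]-3-[2-(1,3-dioxolan-2-yl)ethyl]cyclopent-2-en-1-one
Conditions: Pd(OAc)2 (10 mol %), O2 (1 atm), DMSO, 45 °C
Reagents that add atoms: none
Why: Saegusa–Ito oxidation: the palladium enolate at C5 has only the C1 hydrogen available for β-hydride elimination, so the enone should re-form with the chain now on the β-carbon C1 while C2 is untouched.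

Step 3
Reactants: 4 chain-bearing enone
Product: 6 enol triflate of the C1-methylated ketone (C4–OTf; C4=C5; C1 methyl trans to C2–OTBS and chain cis), via lithium enolate 5 (not isolated)
Conditions: MeLi, CuI, Et2O, −78 → −20 °C; then PhNTf2, THF, −20 °C → rt
Reagents that add atoms: lithium dimethylcuprate, [Li+].C[Cu-]C; N-phenylbis(trifluoromethanesulfonimide), O=S(=O)(N(c1ccccc1)S(=O)(=O)C(F)(F)F)C(F)(F)F
Why: Gilman conjugate addition should create the quaternary centre C1 with methyl entering anti to the adjacent C2 silyloxy group (chain therefore cis to that oxygen, as the target requires), and O-triflation of the regiodefined lithium enolate fixes the double bond at C4=C5.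

Step 4
Reactants: 6 enol triflate
Product: 7 4-[(tert-butyldimethylsilyl)oxy]-3-[2-(1,3-dioxolan-2-yl)ethyl]-1-isopropyl-3-methylcyclopent-1-ene (C4(iPr)=C5; configuration as in 6)
Conditions: iPrZnBr, Pd(dppf)Cl2 (5 mol %), THF, 50 °C
Reagents that add atoms: isopropylzinc bromide, CC(C)[Zn]Br
Why: Negishi coupling of the enol triflate with a secondary alkylzinc halide, where the wide bite angle of dppf favours reductive elimination over β-hydride elimination so that isopropyl should be transferred unrearranged; no stereocentre is affected.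

Step 5
Reactants: 7 isopropyl cyclopentene acetal
Product: 9 oxime of 3-[5-(TBS-oxy)-3-isopropyl-1-methylcyclopent-2-en-1-yl]propanal (E/Z mixture), via aldehyde 8 (not isolated)
Conditions: NH2OH·HCl (3 equiv), EtOH/H2O (4:1), 60 °C
Reagents that add atoms: hydroxylamine hydrochloride, NO.Cl
Why: Acid-mediated acetal cleavage and oxime condensation in one flask; hydroxylamine captures the aldehyde as it forms, which avoids an acid-induced Prins-type attack of the ring alkene, and the hindered secondary TBS ether should survive the weakly acidic medium.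

Step 6
Reactants: 9 oxime
Product: 12 tricyclic isoxazoline (O on C4; C6=N; H-5 cis to the C1 methyl; C4–O cis to C6; isopropyl on the convex face), via hydroximoyl chloride 10 (not isolated), via nitrile oxide 11 (not isolated)
Conditions: NaOCl (aq.), Et3N (cat.), CH2Cl2, 0 °C → rt, high dilution
Reagents that add atoms: none
Why: Intramolecular nitrile oxide–alkene (3+2) cycloaddition: the three-carbon tether on the lower face of C1 can only deliver C6 to C5 and oxygen to C4 suprafacially from that face (oxygen to the more substituted alkene carbon, the intrinsic preference), which should set C5 (H syn to the C1 methyl, cis fusion) and C4 (oxygen syn to C6, isopropyl on the convex face).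

Step 7
Reactants: 12 isoxazoline
Product: 14 cis-diquinane aldol (C6 ketone; C4 tertiary OH; C2 OTBS), via hydroxy imine 13 (not isolated)
Conditions: H2 (1 atm), Raney Ni, B(OH)3, MeOH/H2O (5:1), rt
Reagents that add atoms: water, O
Why: Hydrogenolysis of the isoxazoline N–O bond over Raney Ni, with boric acid hydrolysing the β-hydroxy imine as it forms, is the standard unmasking of an aldol unit and should leave C4 and C5 untouched.

Step 8
Reactants: 14 diquinane aldol
Product: 15 C4 trimethylsilyl ether of the diquinane ketone
Conditions: N-(trimethylsilyl)imidazole, CH2Cl2, rt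
Reagents that add atoms: N-(trimethylsilyl)imidazole, C[Si](C)(C)n1ccnc1
Why: Silyl transfer from N-(trimethylsilyl)imidazole silylates even hindered tertiary alcohols without enolising the ketone, and the ether blocks retro-aldol cleavage and dehydration during enamine formation.

Step 9
Reactants: 15 silylated diquinane ketone; 16 pyrrolidine
Product: 17 pyrrolidine enamine of the diquinane ketone (C6=C9; used crude)
Conditions: pyrrolidine (6 equiv), 4 Å molecular sieves, PhH, 80 °C
Reagents that add atoms: none
Why: Enamine condensation with removal of water; the double bond should form toward the methylene C9 because C5 is a methine held between the fully substituted C1 and C4, so that the tetrasubstituted isomer would suffer prohibitive allylic strain.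

Step 10
Reactants: 18 but-2-ynoic acid; 19 allyl bromide
Product: 20 allyl but-2-ynoate
Conditions: K2CO3, DMF, rt
Reagents that add atoms: none
Why: SN2 O-alkylation of the potassium carboxylate under conditions too mild to isomerise the ynoate to the allenoate.

Step 11
Reactants: 17 diquinane enamine; 20 allyl but-2-ynoate
Product: 22 ring-expanded hydroazulene dienamine ester (N–C6=C7(CO2allyl)–C8(CH3)=C9), via aminocyclobutene 21 (not isolated)
Conditions: 20 (3 equiv), 1,4-dioxane, 90 °C, sealed tube, Ar
Reagents that add atoms: none
Why: The enamine carbon C9 adds in Michael fashion to the methyl-bearing alkyne carbon (future C8) and the ester-stabilised vinyl anion closes on the iminium carbon C6, a stepwise (2+2) cycloaddition that should give the fused aminocyclobutene 21. The closest known reaction type is the two-carbon ring expansion of cyclic ketone enamines with acetylenic esters. The four-membered ring closes by 4-exo-trig attack on the iminium carbon; the seven-membered ring is then formed not by a new bond but by push–pull heterolytic opening of the cyclobutene across the old C6–C9 bond, which merges the four- and five-membered rings. No stereocentre is created: C6 and C9 of 21 are transient, and C1, C2, C4 and C5 are spectators, so the cis fusion is carried over. The step needs C9 and not C5 as the enamine carbon, which the fully substituted neighbours of C5 secure; attack at the β-carbon of the ynoate, which the ester polarisation secures; and cyclisation instead of proton transfer to an open-chain Michael adduct, which the aprotic medium favours. The small trimethylsilyl group at C4 leaves room on the concave face for the nitrogen that is pushed there when C6 becomes tetrahedral.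

Step 12
Reactants: 22 dienamine ester
Product: 23 allyl β-keto ester with free C4–OH (C6 ketone; C7 ester; C8=C9; C7 epimers and enol)
Conditions: 1 M HCl, THF, 0 °C → rt
Reagents that add atoms: water, O
Why: Vinylogous carbamate hydrolysis (C7 protonation, then water adds to the iminium) should release the β-keto ester, and the same dilute acid removes the tertiary TMS ether while the hindered secondary TBS ether stays; C7 is an enolisable centre obtained as a mixture.

Step 13
Reactants: 23 allyl β-keto ester
Product: 25 β,γ-unsaturated hydroazulenone (C6 ketone; C7H2; C8=C9; C4–OH; C2–OTBS), via keto acid 24 (not isolated)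
Conditions: Pd(PPh3)4 (5 mol %), HCO2H, Et3N, THF, rt → 40 °C
Reagents that add atoms: none
Why: Tsuji deallylation–decarboxylation: zerovalent palladium ionises the allyl ester, formate reduces the allyl fragment to propene, and the β-keto acid loses CO2 through its dienol, whose kinetic protonation at C7 under near-neutral conditions should leave the alkene at C8=C9.

Step 14
Reactants: 25 β-hydroxy ketone
Product: 26 C4,C6-diol (C6–OH syn to H-5 and to the C1 methyl)
Conditions: Me4NBH(OAc)3, MeCN/AcOH (1:1), −30 °C
Reagents that add atoms: none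
Why: Evans–Saksena hydroxyl-directed reduction: the C4 oxygen binds boron and the acetoxyborohydride delivers hydride intramolecularly to the face of the C6 carbonyl on which C4 lies (the reagent does not reduce unactivated ketones on its own), so the new C6 hydroxyl should emerge syn to H-5 as in the target.

Step 15
Reactants: 26 diol; 27 3,4,5-trimethoxybenzoyl chloride
Product: 28 C6 3,4,5-trimethoxybenzoate (C4–OH free; C2–OTBS)
Conditions: Et3N, DMAP (cat.), CH2Cl2, 0 °C → rt
Reagents that add atoms: none
Why: DMAP-catalysed acylation of the only reactive hydroxyl: the C6 carbinol is secondary, whereas the C4 carbinol is tertiary and hindered and C2 is still silylated.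

Step 16
Reactants: 28 silylated aroyl ester
Product: 29 C2 alcohol (C6 aroyl ester; C4–OH)
Conditions: HF·pyridine, THF, 0 °C → rt
Reagents that add atoms: none
Why: Fluoride-mediated desilylation under acidic, non-basic conditions, which should spare the aryl ester and the tertiary alcohol and avoid acyl migration.

Step 17
Reactants: 29 C2 alcohol; 30 angelic acid
Product: 32 CNP0112256.1, via mixed anhydride 31 (not isolated)
Conditions: 2,4,6-trichlorobenzoyl chloride, Et3N, toluene, rt; then 29, 80 °C
Reagents that add atoms: none
Why: Yamaguchi-type mixed-anhydride esterification without DMAP, the protocol established for transferring the angeloyl group to hindered secondary alcohols without Z-to-E isomerisation to the tiglate; the tertiary C4 hydroxyl should not compete.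

**Compound list**

1 | (S)-4-[(tert-butyldimethylsilyl)oxy]cyclopent-2-en-1-one | CC(C)(C)[Si](C)(C)O[C@H]1CC(=O)C=C1 | starting material
2 | [2-(1,3-dioxolan-2-yl)ethyl]magnesium bromide (THF solution) | Br[Mg]CCC1OCCO1 | starting material
3 | (3S,4S)-4-(TBS-oxy)-3-[2-(1,3-dioxolan-2-yl)ethyl]-1-(trimethylsilyloxy)cyclopent-1-ene | CC(C)(C)[Si](C)(C)O[C@H]1CC(O[Si](C)(C)C)=C[C@@H]1CCC2OCCO2 | intermediate
4 | (S)-4-(TBS-oxy)-3-[2-(1,3-dioxolan-2-yl)ethyl]cyclopent-2-en-1-one | CC(C)(C)[Si](C)(C)O[C@H]1CC(=O)C=C1CCC2OCCO2 | intermediate
5 | lithium enolate of the C1-methylated ketone (methyl trans to OTBS) | CC(C)(C)[Si](C)(C)O[C@H]1CC(O[Li])=C[C@@]1(C)CCC2OCCO2 | intermediate (not isolated)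
6 | 4-(TBS-oxy)-3-[2-(1,3-dioxolan-2-yl)ethyl]-3-methylcyclopent-1-en-1-yl triflate (methyl trans to OTBS) | CC(C)(C)[Si](C)(C)O[C@H]1CC(OS(=O)(=O)C(F)(F)F)=C[C@@]1(C)CCC2OCCO2 | intermediate
7 | 4-(TBS-oxy)-3-[2-(1,3-dioxolan-2-yl)ethyl]-1-isopropyl-3-methylcyclopent-1-ene | CC(C)(C)[Si](C)(C)O[C@H]1CC(C(C)C)=C[C@@]1(C)CCC2OCCO2 | intermediate
8 | 3-[5-(TBS-oxy)-3-isopropyl-1-methylcyclopent-2-en-1-yl]propanal | CC(C)(C)[Si](C)(C)O[C@H]1CC(C(C)C)=C[C@@]1(C)CCC=O | intermediate (not isolated)
9 | oxime of 8 | CC(C)(C)[Si](C)(C)O[C@H]1CC(C(C)C)=C[C@@]1(C)CCC=NO | intermediate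
10 | hydroximoyl chloride of 9 | CC(C)(C)[Si](C)(C)O[C@H]1CC(C(C)C)=C[C@@]1(C)CCC(Cl)=NO | intermediate (not isolated)
11 | nitrile oxide | CC(C)(C)[Si](C)(C)O[C@H]1CC(C(C)C)=C[C@@]1(C)CCC#[N+][O-] | intermediate (not isolated)
12 | tricyclic isoxazoline (O–C4, N=C6, cis-fused) | CC(C)(C)[Si](C)(C)O[C@H]1C[C@](O3)(C(C)C)[C@H]2C(=N3)CC[C@@]12C | intermediate
13 | β-hydroxy imine (C6=NH, C4–OH) | CC(C)(C)[Si](C)(C)O[C@H]1C[C@](O)(C(C)C)[C@H]2C(=N)CC[C@@]12C | intermediate (not isolated)
14 | cis-diquinane aldol (C6 ketone, C4–OH, C2–OTBS) | CC(C)(C)[Si](C)(C)O[C@H]1C[C@](O)(C(C)C)[C@H]2C(=O)CC[C@@]12C | intermediate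
15 | C4 trimethylsilyl ether of 14 | CC(C)(C)[Si](C)(C)O[C@H]1C[C@](O[Si](C)(C)C)(C(C)C)[C@H]2C(=O)CC[C@@]12C | intermediate
16 | pyrrolidine | C1CCNC1 | starting material
17 | pyrrolidine enamine of 15 (C6=C9) | CC(C)(C)[Si](C)(C)O[C@H]1C[C@](O[Si](C)(C)C)(C(C)C)[C@H]2C(N3CCCC3)=CC[C@@]12C | intermediate
18 | but-2-ynoic acid | CC#CC(=O)O | starting material
19 | allyl bromide | C=CCBr | starting material
20 | allyl but-2-ynoate | CC#CC(=O)OCC=C | intermediate
21 | fused aminocyclobutene (C6–C7=C8–C9 ring on the convex face) | CC(C)(C)[Si](C)(C)O[C@H]1C[C@](O[Si](C)(C)C)(C(C)C)[C@H]2[C@]3(N4CCCC4)C(C(=O)OCC=C)=C(C)[C@@H]3C[C@@]12C | intermediate (not isolated)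
22 | ring-expanded hydroazulene dienamine allyl ester | CC(C)(C)[Si](C)(C)O[C@H]1C[C@](O[Si](C)(C)C)(C(C)C)[C@H]2C(N3CCCC3)=C(C(=O)OCC=C)C(C)=CC[C@@]12C | intermediate
23 | allyl β-keto ester (C4–OH free, C7 undefined) | CC(C)(C)[Si](C)(C)O[C@H]1C[C@](O)(C(C)C)[C@H]2C(=O)C(C(=O)OCC=C)C(C)=CC[C@@]12C | intermediate
24 | β-keto acid | CC(C)(C)[Si](C)(C)O[C@H]1C[C@](O)(C(C)C)[C@H]2C(=O)C(C(=O)O)C(C)=CC[C@@]12C | intermediate (not isolated)
25 | β,γ-unsaturated hydroazulenone | CC(C)(C)[Si](C)(C)O[C@H]1C[C@](O)(C(C)C)[C@H]2C(=O)CC(C)=CC[C@@]12C | intermediate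
26 | C4,C6-diol | CC(C)(C)[Si](C)(C)O[C@H]1C[C@](O)(C(C)C)[C@H]2[C@H](O)CC(C)=CC[C@@]12C | intermediate
27 | 3,4,5-trimethoxybenzoyl chloride | COc1cc(C(=O)Cl)cc(OC)c1OC | starting material
28 | C6 3,4,5-trimethoxybenzoate, C2–OTBS | CC(C)(C)[Si](C)(C)O[C@H]1C[C@](O)(C(C)C)[C@H]2[C@H](OC(=O)c3cc(OC)c(OC)c(OC)c3)CC(C)=CC[C@@]12C | intermediate
29 | C6 3,4,5-trimethoxybenzoate, C2–OH | O[C@H]1C[C@](O)(C(C)C)[C@H]2[C@H](OC(=O)c3cc(OC)c(OC)c(OC)c3)CC(C)=CC[C@@]12C | intermediate
30 | angelic acid, (Z)-2-methylbut-2-enoic acid | C/C=C(/C)C(=O)O | starting material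
31 | angelic 2,4,6-trichlorobenzoic anhydride | C/C=C(/C)C(=O)OC(=O)c1c(Cl)cc(Cl)cc1Cl | intermediate (not isolated)
32 | CNP0112256.1 | C/C=C(/C)C(=O)O[C@H]1C[C@](O)(C(C)C)[C@H]2[C@H](OC(=O)c3cc(OC)c(OC)c(OC)c3)CC(C)=CC[C@@]12C | target

**Step count and risk**

Total step count: 17. Longest linear sequence: 16 (steps 1–9 and 11–17; step 10 is a one-step side branch).

Steps most likely to fail:

Step 11 (key step). After the first C9–C8 bond is made, proton transfer within the zwitterion can outrun closure onto the crowded iminium carbon C6, so that the reaction stops at the open-chain Michael adduct; the hindered enamine may also fail to engage the β-methyl ynoate at a useful rate. The fallback sets out from ketone 15 and comes back at β-keto ester 23, and it separates cycloaddition from ring opening. LiN(iPr)2 and TMSCl (THF, −78 °C) should give the kinetic trimethylsilyl enol ether F1 with the double bond at C6=C9. With allyl but-2-ynoate 20 and EtAlCl2 (CH2Cl2, −78 → 0 °C), a Lewis-acid-promoted (2+2) cycloaddition should give the 6-siloxy cyclobutene F2. Bu4NF (THF, 0 °C) should then free the cyclobutanolate, whose strain-driven retro-aldol cleavage of C6–C9, with loss of the C4 trimethylsilyl group, leads after protonation to 23.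

Step 17. Acylation of the C2 hydroxyl, which sits on the concave face next to the quaternary C1, may be so slow that prolonged heating isomerises the angeloyl unit to the tigloyl isomer. The fallback sets out from alcohol 29 and comes back at target 32, building the alkene after the ester. Esterification with 2-[bis(2,2,2-trifluoroethoxy)phosphoryl]propanoic acid (DCC, DMAP, CH2Cl2) should give the phosphonopropanoate F3. Still–Gennari olefination (KN(SiMe3)2, 18-crown-6, THF, −78 °C, then acetaldehyde) should then form the (Z)-2-methylbut-2-enoate in place.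

Step 6. The nitrile oxide may dimerise, or hypochlorite may chlorinate the electron-rich trisubstituted alkene, before cycloaddition onto the hindered C4=C5 bond takes place. The fallback sets out from enone 4 and comes back at aldol 14, closing ring B by an aldol addition instead. Me2CuLi (Et2O, −78 → −20 °C, NH4Cl quench) should give the 3-methyl ketone F4 with methyl anti to OTBS. 1 M HCl in THF should hydrolyse the acetal and let the enol of the C4 ketone add to the C6 aldehyde, giving the cis-fused hydroxy ketone F5. iPrMgBr with CeCl3 (THF, −78 °C, excess) should add to the C4 carbonyl from the convex face to give diol F6. Dess–Martin periodinane (NaHCO3, CH2Cl2) should then oxidise the secondary C6 carbinol to 14.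

**Further compounds**

F1 | step 11 | trimethylsilyl enol ether of 15 (C6=C9) | CC(C)(C)[Si](C)(C)O[C@H]1C[C@](O[Si](C)(C)C)(C(C)C)[C@H]2C(O[Si](C)(C)C)=CC[C@@]12C
F2 | step 11 | 6-siloxy cyclobutene from F1 and 20 | CC(C)(C)[Si](C)(C)O[C@H]1C[C@](O[Si](C)(C)C)(C(C)C)[C@H]2[C@]3(O[Si](C)(C)C)C(C(=O)OCC=C)=C(C)[C@@H]3C[C@@]12C
F3 | step 17 | C2 2-[bis(2,2,2-trifluoroethoxy)phosphoryl]propanoate of 29 | CC(C(=O)O[C@H]1C[C@](O)(C(C)C)[C@H]2[C@H](OC(=O)c3cc(OC)c(OC)c(OC)c3)CC(C)=CC[C@@]12C)P(=O)(OCC(F)(F)F)OCC(F)(F)F
F4 | step 6 | 4-(TBS-oxy)-3-[2-(1,3-dioxolan-2-yl)ethyl]-3-methylcyclopentan-1-one (methyl trans to OTBS) | CC(C)(C)[Si](C)(C)O[C@H]1CC(=O)C[C@@]1(C)CCC2OCCO2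
F5 | step 6 | cis-diquinane with C4 ketone and C6 hydroxyl (C6 epimers) | CC(C)(C)[Si](C)(C)O[C@H]1CC(=O)[C@H]2C(O)CC[C@@]12C
F6 | step 6 | cis-diquinane C4,C6-diol (C4 isopropyl on the convex face) | CC(C)(C)[Si](C)(C)O[C@H]1C[C@](O)(C(C)C)[C@H]2C(O)CC[C@@]12C
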